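**Retrosynthetic overview**

1. The strategy rests on the pyran ring (O2, C1, C8a, C4a, C4, C3): it is a 2H-pyran whose only sp3 atom, C1, is a bare CH2 between O2 and C8a, so it is the valence isomer of the 1-oxatriene O=C3–C4=C4a–C8a=C1H2.
2. Target 26 ⇐ protected pyran 25 ⇐ enone-ketone 21 + formaldehyde: C1–C8a by Mannich addition and elimination, C1–O2 by oxa-6π closure. The pyran is the only ring made and it is made last.
3. 21 ⇐ thioester 19 + propenylboronic acid (C3–propenyl bond); 19 ⇐ enone 15 + thioacetate enol silane 17 (C4a–C4 bond), with re-oxidation to the C8a=C4a enone.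
4. 15 ⇐ α-ketol 13 ⇐ alkene 11: C7–O by dihydroxylation anti to the C6 chain, then C8 oxidation and C8a=C4a dehydrogenation.
5. 11 ⇐ (S)-allylic alcohol 2 by Johnson–Claisen transfer of chirality to C6 and heptyl ketone formation; 2 ⇐ the purchased carbocycle 1 by CBS reduction.

Key step: step 11

Remark: atom labels are those of the isochromene core of the target (O2, C1, C3 to C8a; C1' and C2' are the CH2 and ketone carbon of the 2-oxononyl chain) and are kept for all intermediates; the C7 hydroxyl is carried as its triethylsilyl ether and C2' as its dioxolane through the key step.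

**Route**

Step 1
Reactants: 1 2-methylcyclohex-2-en-1-one
Product: 2 (1S)-2-methylcyclohex-2-en-1-ol
Conditions: (R)-2-methyl-CBS-oxazaborolidine (10 mol%), BH3·SMe2, THF, −20 °C; MeOH, then aq. work-up
Reagents that add atoms: none
Why: Corey–Bakshi–Shibata reduction, in which the oxazaborolidine–borane complex delivers hydride to one carbonyl face with the methyl-bearing alkene arm as the large group, should set the carbinol centre (the future C8) as S.

Step 2
Reactants: 2 (1S)-2-methylcyclohex-2-en-1-ol; 3 triethyl orthoacetate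
Product: 5 ethyl 2-[(1S)-2-methylcyclohex-2-en-1-yl]acetate, via ketene acetal 4 (not isolated)
Conditions: EtCO2H (cat.), neat 3, 140 °C, EtOH distilled off
Reagents that add atoms: triethyl orthoacetate, CC(OCC)(OCC)OCC
Why: Johnson–Claisen rearrangement, in which the suprafacial [3,3] shift of ketene acetal 4 within the ring forms the C6–C1' bond on the face of the breaking C8–O bond, should fix C6 as S and move the alkene to C7=C8.

Step 3
Reactants: 5 ethyl 2-[(1S)-2-methylcyclohex-2-en-1-yl]acetate; 6 N,O-dimethylhydroxylamine hydrochloride; 7 heptylmagnesium bromide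
Product: 9 1-[(1S)-2-methylcyclohex-2-en-1-yl]nonan-2-one, via Weinreb amide 8 (not isolated)
Conditions: 6, iPrMgCl (2 equiv per 6), THF, −20 °C; then 7, 0 °C to rt; aq. NH4Cl
Reagents that add atoms: heptylmagnesium bromide, CCCCCCC[Mg]Br; N,O-dimethylhydroxylamine hydrochloride, CNOC.Cl (its atoms stay only in intermediate 8)
Why: Weinreb ketone synthesis run in one flask, in which the chloromagnesium amide converts the ester into amide 8 and the chelated tetrahedral adduct of 8 with the Grignard reagent stops at the ketone stage.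

Step 4
Reactants: 9 1-[(1S)-2-methylcyclohex-2-en-1-yl]nonan-2-one; 10 ethane-1,2-diol
Product: 11 2-heptyl-2-{[(1S)-2-methylcyclohex-2-en-1-yl]methyl}-1,3-dioxolane
Conditions: p-TsOH·H2O (cat.), benzene, reflux, Dean–Stark
Reagents that add atoms: ethane-1,2-diol, OCCO
Why: Acid-catalysed ketalisation with azeotropic removal of water masks the C2' ketone, the trisubstituted ring alkene being inert to these conditions.

Step 5
Reactants: 11 2-heptyl-2-{[(1S)-2-methylcyclohex-2-en-1-yl]methyl}-1,3-dioxolane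
Product: 12 (1R,2S,3S)-3-[(2-heptyl-1,3-dioxolan-2-yl)methyl]-2-methylcyclohexane-1,2-diol
Conditions: OsO4 (2 mol%), N-methylmorpholine N-oxide, acetone/H2O, rt
Reagents that add atoms: OsO4 (oxygen carrier), O=[Os](=O)(=O)=O; N-methylmorpholine N-oxide, C[N+]1([O-])CCOCC1; water, O
Why: Catalytic OsO4 syn-dihydroxylation should occur on the alkene face opposite the C6 side chain, which allylic strain with the C7 methyl holds pseudoaxial, so that C7 is set as S with its hydroxyl trans to the C6 chain.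

Step 6
Reactants: 12 (1R,2S,3S)-3-[(2-heptyl-1,3-dioxolan-2-yl)methyl]-2-methylcyclohexane-1,2-diol
Product: 13 (2S,3S)-3-[(2-heptyl-1,3-dioxolan-2-yl)methyl]-2-hydroxy-2-methylcyclohexan-1-one
Conditions: (COCl)2, DMSO, CH2Cl2, −78 °C; Et3N, −78 to 0 °C
Reagents that add atoms: none
Why: Swern oxidation converts the secondary C8 alcohol into the ketone, while the tertiary C7 alcohol cannot be oxidised and the base-free activation leaves the dioxolane intact.

Step 7
Reactants: 13 (2S,3S)-3-[(2-heptyl-1,3-dioxolan-2-yl)methyl]-2-hydroxy-2-methylcyclohexan-1-one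
Product: 15 (5S,6S)-5-[(2-heptyl-1,3-dioxolan-2-yl)methyl]-6-methyl-6-(triethylsilyloxy)cyclohex-2-en-1-one, via bis-silyl enol ether 14 (not isolated)
Conditions: Et3SiOTf (2.4 equiv), Et3N, CH2Cl2, 0 °C; aq. NaHCO3 wash; then Pd(OAc)2 (1.1 equiv), MeCN, rt
Reagents that add atoms: triethylsilyl trifluoromethanesulfonate, CC[Si](CC)(CC)OS(=O)(=O)C(F)(F)F
Why: Silylation then Saegusa–Ito oxidation: because C7 is quaternary the ketone can enolise only toward C8a, so a single silyl enol ether forms and β-hydride elimination gives the C8a=C4a enone, the C7 hydroxyl being capped as its silyl ether in the same operation.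

Step 8
Reactants: 16 S-ethyl ethanethioate
Product: 17 1-(ethylsulfanyl)-1-(trimethylsilyloxy)ethene
Conditions: LiN(iPr)2, Me3SiCl, THF, −78 °C
Reagents that add atoms: chlorotrimethylsilane, C[Si](C)(C)Cl
Why: Kinetic deprotonation of the thioester and O-silylation of its enolate (silyl ketene acetal formation) gives the acetate donor for the next step.

Step 9
Reactants: 15 (5S,6S)-5-[(2-heptyl-1,3-dioxolan-2-yl)methyl]-6-methyl-6-(triethylsilyloxy)cyclohex-2-en-1-one; 17 1-(ethylsulfanyl)-1-(trimethylsilyloxy)ethene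
Product: 19 S-ethyl 2-[(4S,5S)-5-[(2-heptyl-1,3-dioxolan-2-yl)methyl]-4-methyl-3-oxo-4-(triethylsilyloxy)cyclohex-1-en-1-yl]ethanethioate, via silyl enol ether 18 (not isolated)
Conditions: 17 (1.2 equiv), Bu4N[Ph3SiF2] (5 mol%), THF, −78 to −40 °C; solvent exchange; then Pd(OAc)2 (1.3 equiv), MeCN, rt
Reagents that add atoms: 1-(ethylsulfanyl)-1-(trimethylsilyloxy)ethene, C=C(O[Si](C)(C)C)SCC
Why: Fluoride-initiated Mukaiyama–Michael addition places the thioacetate unit at C4a with silyl transfer to the ring enolate, and Saegusa–Ito oxidation of the regiodefined enol ether 18 restores the C8a=C4a enone and erases the transient C4a stereocentre.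

Step 10
Reactants: 19 S-ethyl 2-[(4S,5S)-5-[(2-heptyl-1,3-dioxolan-2-yl)methyl]-4-methyl-3-oxo-4-(triethylsilyloxy)cyclohex-1-en-1-yl]ethanethioate; 20 (E)-prop-1-en-1-ylboronic acid
Product: 21 (5S,6S)-5-[(2-heptyl-1,3-dioxolan-2-yl)methyl]-6-methyl-3-[(3E)-2-oxopent-3-en-1-yl]-6-(triethylsilyloxy)cyclohex-2-en-1-one
Conditions: Pd2(dba)3 (2.5 mol%), P(2-furyl)3 (15 mol%), Cu(O2C-2-C4H3S) (monovalent copper thiophene-2-carboxylate, 1.6 equiv), THF, 50 °C
Reagents that add atoms: (E)-prop-1-en-1-ylboronic acid, C/C=C/B(O)O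
Why: Liebeskind–Srogl coupling, in which zerovalent palladium and the copper carboxylate cofactor exchange the ethylsulfanyl group for the propenyl group without base and with retention of the E geometry, should leave the enone, the ketal and the acidic C4 methylene untouched.

Step 11
Reactants: 21 (5S,6S)-5-[(2-heptyl-1,3-dioxolan-2-yl)methyl]-6-methyl-3-[(3E)-2-oxopent-3-en-1-yl]-6-(triethylsilyloxy)cyclohex-2-en-1-one; 22 paraformaldehyde
Product: 25 (6S,7S)-6-[(2-heptyl-1,3-dioxolan-2-yl)methyl]-7-methyl-3-[(1E)-prop-1-en-1-yl]-7-(triethylsilyloxy)-6,7-dihydro-1H-isochromen-8(5H)-one, via Mannich base 23 (not isolated), via methylene dienone 24 (not isolated)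
Conditions: (CH2O)n (3 equiv), PhNHMe·CF3CO2H (0.5 equiv), THF, 60 °C
Reagents that add atoms: paraformaldehyde (as formaldehyde), C=O
Why: Proposed new method: the iminium ion formed from formaldehyde and the amine salt should be attacked by the extended dienol of 21 (C4 is α to the C3 ketone and γ to the C8 enone) through C8a, the α-terminus at which such dienolates normally react, to give Mannich base 23, and E1cB loss of N-methylaniline from the doubly activated C8a–H then leaves methylene dienone 24, the 1-oxatriene O=C3–C4=C4a–C8a=C1H2. The closest known reactions are the Knoevenagel/oxa-6π formal [3+3] synthesis of 2H-pyrans from 1,3-dicarbonyls and enals and the amine-salt α-methylenation of ketones with formaldehyde, whereas this vinylogous [5+1] combination has not been shown. The pyran ring closes by thermal disrotatory oxa-6π electrocyclisation forming C1–O2 (6-endo addition of the C3 enol oxygen to the exocyclic methylene would make the same bond), driven by loss of the exocyclic methylene and gain of the doubly vinylogous ester O2–C3=C4–C4a=C8a–C8=O locked in a fused ring. No stereocentre is created because C1 is CH2, and C6 and C7 are not epimerisable under the conditions. The step needs attack at C8a rather than C4: a C4 adduct can revert by retro-Mannich reaction and its methylene product cannot close onto the C8 oxygen because C4 and C8 lie trans across the ring C4a=C8a bond, whereas the C8a pathway is drained irreversibly; the dioxolane keeps C2' out of an aldol with C4 and the silyl ether blocks α-ketol rearrangement.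

Step 12
Reactants: 25 (6S,7S)-6-[(2-heptyl-1,3-dioxolan-2-yl)methyl]-7-methyl-3-[(1E)-prop-1-en-1-yl]-7-(triethylsilyloxy)-6,7-dihydro-1H-isochromen-8(5H)-one
Product: 26 (6S,7S)-7-hydroxy-7-methyl-6-(2-oxononyl)-3-[(1E)-prop-1-en-1-yl]-6,7-dihydro-1H-isochromen-8(5H)-one
Conditions: HF (48% aq.), MeCN, 0 °C to rt
Reagents that add atoms: water, O
Why: Acidic global deprotection, in which aqueous HF cleaves the tertiary silyl ether and hydrolyses the dioxolane in one operation, should be tolerated by the doubly vinylogous ester of the pyranone, which recloses if it opens reversibly.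

**Compound list**

1 | 2-methylcyclohex-2-en-1-one | CC1=CCCCC1=O | starting material
2 | (1S)-2-methylcyclohex-2-en-1-ol | O[C@@H]1C(C)=CCCC1 | intermediate
3 | triethyl orthoacetate | CC(OCC)(OCC)OCC | starting material
4 | 1-ethoxy-1-{[(1S)-2-methylcyclohex-2-en-1-yl]oxy}ethene | C=C(OCC)O[C@@H]1C(C)=CCCC1 | intermediate (not isolated)
5 | ethyl 2-[(1S)-2-methylcyclohex-2-en-1-yl]acetate | CCOC(=O)C[C@H]1C(C)=CCCC1 | intermediate
6 | N,O-dimethylhydroxylamine hydrochloride | CNOC.Cl | starting material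
7 | heptylmagnesium bromide | CCCCCCC[Mg]Br | starting material
8 | N-methoxy-N-methyl-2-[(1S)-2-methylcyclohex-2-en-1-yl]acetamide | CON(C)C(=O)C[C@H]1C(C)=CCCC1 | intermediate (not isolated)
9 | 1-[(1S)-2-methylcyclohex-2-en-1-yl]nonan-2-one | CCCCCCCC(=O)C[C@H]1C(C)=CCCC1 | intermediate
10 | ethane-1,2-diol | OCCO | starting material
11 | 2-heptyl-2-{[(1S)-2-methylcyclohex-2-en-1-yl]methyl}-1,3-dioxolane | CCCCCCCC1(C[C@H]2C(C)=CCCC2)OCCO1 | intermediate
12 | (1R,2S,3S)-3-[(2-heptyl-1,3-dioxolan-2-yl)methyl]-2-methylcyclohexane-1,2-diol | O[C@@H]1CCC[C@@H](CC2(CCCCCCC)OCCO2)[C@]1(C)O | intermediate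
13 | (2S,3S)-3-[(2-heptyl-1,3-dioxolan-2-yl)methyl]-2-hydroxy-2-methylcyclohexan-1-one | O=C1CCC[C@@H](CC2(CCCCCCC)OCCO2)[C@]1(C)O | intermediate
14 | triethyl({(5S,6S)-5-[(2-heptyl-1,3-dioxolan-2-yl)methyl]-6-methyl-6-(triethylsilyloxy)cyclohex-1-en-1-yl}oxy)silane | CC[Si](CC)(CC)OC1=CCC[C@@H](CC2(CCCCCCC)OCCO2)[C@]1(C)O[Si](CC)(CC)CC | intermediate (not isolated)
15 | (5S,6S)-5-[(2-heptyl-1,3-dioxolan-2-yl)methyl]-6-methyl-6-(triethylsilyloxy)cyclohex-2-en-1-one | O=C1C=CC[C@@H](CC2(CCCCCCC)OCCO2)[C@]1(C)O[Si](CC)(CC)CC | intermediate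
16 | S-ethyl ethanethioate | CCSC(C)=O | starting material
17 | 1-(ethylsulfanyl)-1-(trimethylsilyloxy)ethene | C=C(O[Si](C)(C)C)SCC | intermediate
18 | S-ethyl 2-[(1S,4S,5S)-5-[(2-heptyl-1,3-dioxolan-2-yl)methyl]-4-methyl-4-(triethylsilyloxy)-3-(trimethylsilyloxy)cyclohex-2-en-1-yl]ethanethioate | CCSC(=O)C[C@H]1C=C(O[Si](C)(C)C)[C@@](C)(O[Si](CC)(CC)CC)[C@H](CC2(CCCCCCC)OCCO2)C1 | intermediate (not isolated)
19 | S-ethyl 2-[(4S,5S)-5-[(2-heptyl-1,3-dioxolan-2-yl)methyl]-4-methyl-3-oxo-4-(triethylsilyloxy)cyclohex-1-en-1-yl]ethanethioate | CCSC(=O)CC1=CC(=O)[C@@](C)(O[Si](CC)(CC)CC)[C@H](CC2(CCCCCCC)OCCO2)C1 | intermediate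
20 | (E)-prop-1-en-1-ylboronic acid | C/C=C/B(O)O | starting material
21 | (5S,6S)-5-[(2-heptyl-1,3-dioxolan-2-yl)methyl]-6-methyl-3-[(3E)-2-oxopent-3-en-1-yl]-6-(triethylsilyloxy)cyclohex-2-en-1-one | C/C=C/C(=O)CC1=CC(=O)[C@@](C)(O[Si](CC)(CC)CC)[C@H](CC2(CCCCCCC)OCCO2)C1 | intermediate (key-step precursor)
22 | paraformaldehyde (source of formaldehyde) | C=O | starting material
23 | (2S,3S,5Z)-3-[(2-heptyl-1,3-dioxolan-2-yl)methyl]-2-methyl-6-{[methyl(phenyl)amino]methyl}-5-[(3E)-2-oxopent-3-en-1-ylidene]-2-(triethylsilyloxy)cyclohexan-1-one (both epimers at the aminomethyl-bearing carbon C8a) | C/C=C/C(=O)/C=C1/C[C@@H](CC2(CCCCCCC)OCCO2)[C@](C)(O[Si](CC)(CC)CC)C(=O)C1CN(C)c3ccccc3 | intermediate (not isolated)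
24 | (2S,3S,5Z)-3-[(2-heptyl-1,3-dioxolan-2-yl)methyl]-2-methyl-6-methylidene-5-[(3E)-2-oxopent-3-en-1-ylidene]-2-(triethylsilyloxy)cyclohexan-1-one | C/C=C/C(=O)/C=C1/C[C@@H](CC2(CCCCCCC)OCCO2)[C@](C)(O[Si](CC)(CC)CC)C(=O)C1=C | intermediate (not isolated)
25 | (6S,7S)-6-[(2-heptyl-1,3-dioxolan-2-yl)methyl]-7-methyl-3-[(1E)-prop-1-en-1-yl]-7-(triethylsilyloxy)-6,7-dihydro-1H-isochromen-8(5H)-one | C/C=C/C1=CC2=C(CO1)C(=O)[C@@](C)(O[Si](CC)(CC)CC)[C@H](CC3(CCCCCCC)OCCO3)C2 | intermediate (key-step product)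
26 | (6S,7S)-7-hydroxy-7-methyl-6-(2-oxononyl)-3-[(1E)-prop-1-en-1-yl]-6,7-dihydro-1H-isochromen-8(5H)-one | C/C=C/C1=CC2=C(CO1)C(=O)[C@@](C)(O)[C@H](CC(=O)CCCCCCC)C2 | target

**Step count and risk**

Total step count: 12. Longest linear sequence: 11 steps (steps 1 to 7 and 9 to 12, from 1); step 8 prepares reagent 17.

Steps most likely to fail:

1. Step 11 (proposed new method). The Mannich attack may go to C4 instead of C8a, the transient methylene ketone may oligomerise, or the dienol may cyclise onto the propenyl ketone before the pyran closes. The fallback sets out from enone 15, in which C4a is still unsubstituted, so the one-carbon unit can be fixed at C8a without ambiguity. Morita–Baylis–Hillman reaction with aqueous formaldehyde (DMAP cat., THF/H2O) should give hydroxymethyl enone F1, and TBSCl/imidazole then gives silyl ether F2. Addition of 17 under the conditions of step 9 gives silyl enol ether F3, which Pd(OAc)2 oxidises to thioester F4, and coupling with 20 as in step 10 gives dienone F5. Buffered HF·pyridine at 0 °C, which should spare the hindered tertiary silyl ether, frees primary alcohol F6. With catalytic pyridinium p-toluenesulfonate F6 adds to the C3 ketone and loses water, a cyclodehydration that closes the pyran and rejoins the route at 25.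

2. Step 9. The conjugate addition may give 1,2-addition or lose thiolate from the thioester enolate, and the sulfur may interfere with the palladium oxidation. The fallback sets out from 15 and uses a soft donor and a metal-free dehydrogenation. Meldrum's acid with catalytic Et3N in MeCN adds to C4a to give adduct F7. Pyridine/H2O at 100 °C opens the dioxanedione and decarboxylates it to acid F8, and EtSH, EDC·HCl and DMAP give thioester F9. IBX in DMSO/toluene at 70 °C then dehydrogenates the ring ketone, which can enolise only toward C8a, and the route is rejoined at 19.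

3. Step 10. Copper may enolise the doubly activated C4 methylene next to the thioester so that deacylation outruns transmetalation, or the propenyl group may isomerise. The fallback sets out from 15 and replaces the acyl coupling by an aldol-level donor. 2,4-Bis(trimethylsilyloxy)pent-1-ene F10 (from 4-hydroxypentan-2-one, LiN(iPr)2, Me3SiCl) is added under the conditions of step 9 to give silyl enol ether F11, and Pd(OAc)2 gives enone F12. Aqueous citric acid frees the secondary alcohol to give β-hydroxy ketone F13. MsCl/Et3N gives mesylate F14, which eliminates on addition of DBU to the E enone, rejoining the route at 21.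

**Further compounds**

F1 | step 11 | (5S,6S)-5-[(2-heptyl-1,3-dioxolan-2-yl)methyl]-2-(hydroxymethyl)-6-methyl-6-(triethylsilyloxy)cyclohex-2-en-1-one | O=C1C(CO)=CC[C@@H](CC2(CCCCCCC)OCCO2)[C@]1(C)O[Si](CC)(CC)CC
F2 | step 11 | (5S,6S)-2-{[tert-butyl(dimethyl)silyl]oxymethyl}-5-[(2-heptyl-1,3-dioxolan-2-yl)methyl]-6-methyl-6-(triethylsilyloxy)cyclohex-2-en-1-one | O=C1C(CO[Si](C)(C)C(C)(C)C)=CC[C@@H](CC2(CCCCCCC)OCCO2)[C@]1(C)O[Si](CC)(CC)CC
F3 | step 11 | S-ethyl 2-[(1S,4S,5S)-2-{[tert-butyl(dimethyl)silyl]oxymethyl}-5-[(2-heptyl-1,3-dioxolan-2-yl)methyl]-4-methyl-4-(triethylsilyloxy)-3-(trimethylsilyloxy)cyclohex-2-en-1-yl]ethanethioate | CCSC(=O)C[C@H]1C(CO[Si](C)(C)C(C)(C)C)=C(O[Si](C)(C)C)[C@@](C)(O[Si](CC)(CC)CC)[C@H](CC2(CCCCCCC)OCCO2)C1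
F4 | step 11 | S-ethyl 2-[(4S,5S)-2-{[tert-butyl(dimethyl)silyl]oxymethyl}-5-[(2-heptyl-1,3-dioxolan-2-yl)methyl]-4-methyl-3-oxo-4-(triethylsilyloxy)cyclohex-1-en-1-yl]ethanethioate | CCSC(=O)CC1=C(CO[Si](C)(C)C(C)(C)C)C(=O)[C@@](C)(O[Si](CC)(CC)CC)[C@H](CC2(CCCCCCC)OCCO2)C1
F5 | step 11 | (5S,6S)-2-{[tert-butyl(dimethyl)silyl]oxymethyl}-5-[(2-heptyl-1,3-dioxolan-2-yl)methyl]-6-methyl-3-[(3E)-2-oxopent-3-en-1-yl]-6-(triethylsilyloxy)cyclohex-2-en-1-one | C/C=C/C(=O)CC1=C(CO[Si](C)(C)C(C)(C)C)C(=O)[C@@](C)(O[Si](CC)(CC)CC)[C@H](CC2(CCCCCCC)OCCO2)C1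
F6 | step 11 | (5S,6S)-5-[(2-heptyl-1,3-dioxolan-2-yl)methyl]-2-(hydroxymethyl)-6-methyl-3-[(3E)-2-oxopent-3-en-1-yl]-6-(triethylsilyloxy)cyclohex-2-en-1-one | C/C=C/C(=O)CC1=C(CO)C(=O)[C@@](C)(O[Si](CC)(CC)CC)[C@H](CC2(CCCCCCC)OCCO2)C1
F7 | step 9 | 5-[(1R,4S,5S)-5-[(2-heptyl-1,3-dioxolan-2-yl)methyl]-4-methyl-3-oxo-4-(triethylsilyloxy)cyclohexyl]-2,2-dimethyl-1,3-dioxane-4,6-dione | CC1(C)OC(=O)C(C(=O)O1)[C@H]2CC(=O)[C@@](C)(O[Si](CC)(CC)CC)[C@H](CC3(CCCCCCC)OCCO3)C2
F8 | step 9 | 2-[(1R,4S,5S)-5-[(2-heptyl-1,3-dioxolan-2-yl)methyl]-4-methyl-3-oxo-4-(triethylsilyloxy)cyclohexyl]acetic acid | OC(=O)C[C@H]1CC(=O)[C@@](C)(O[Si](CC)(CC)CC)[C@H](CC2(CCCCCCC)OCCO2)C1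
F9 | step 9 | S-ethyl 2-[(1R,4S,5S)-5-[(2-heptyl-1,3-dioxolan-2-yl)methyl]-4-methyl-3-oxo-4-(triethylsilyloxy)cyclohexyl]ethanethioate | CCSC(=O)C[C@H]1CC(=O)[C@@](C)(O[Si](CC)(CC)CC)[C@H](CC2(CCCCCCC)OCCO2)C1
F10 | step 10 | 2,4-bis(trimethylsilyloxy)pent-1-ene (racemic) | C=C(O[Si](C)(C)C)CC(C)O[Si](C)(C)C
F11 | step 10 | 1-[(1S,4S,5S)-5-[(2-heptyl-1,3-dioxolan-2-yl)methyl]-4-methyl-4-(triethylsilyloxy)-3-(trimethylsilyloxy)cyclohex-2-en-1-yl]-4-(trimethylsilyloxy)pentan-2-one (both epimers at C4 of the pentanone chain) | CC(O[Si](C)(C)C)CC(=O)C[C@H]1C=C(O[Si](C)(C)C)[C@@](C)(O[Si](CC)(CC)CC)[C@H](CC2(CCCCCCC)OCCO2)C1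
F12 | step 10 | (5S,6S)-5-[(2-heptyl-1,3-dioxolan-2-yl)methyl]-6-methyl-3-[2-oxo-4-(trimethylsilyloxy)pentyl]-6-(triethylsilyloxy)cyclohex-2-en-1-one (both side-chain epimers) | CC(O[Si](C)(C)C)CC(=O)CC1=CC(=O)[C@@](C)(O[Si](CC)(CC)CC)[C@H](CC2(CCCCCCC)OCCO2)C1
F13 | step 10 | (5S,6S)-5-[(2-heptyl-1,3-dioxolan-2-yl)methyl]-3-(4-hydroxy-2-oxopentyl)-6-methyl-6-(triethylsilyloxy)cyclohex-2-en-1-one (both side-chain epimers) | CC(O)CC(=O)CC1=CC(=O)[C@@](C)(O[Si](CC)(CC)CC)[C@H](CC2(CCCCCCC)OCCO2)C1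
F14 | step 10 | 5-[(4S,5S)-5-[(2-heptyl-1,3-dioxolan-2-yl)methyl]-4-methyl-3-oxo-4-(triethylsilyloxy)cyclohex-1-en-1-yl]-4-oxopentan-2-yl methanesulfonate (both side-chain epimers) | CC(OS(C)(=O)=O)CC(=O)CC1=CC(=O)[C@@](C)(O[Si](CC)(CC)CC)[C@H](CC2(CCCCCCC)OCCO2)C1
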